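The carbocycle is opened at C3–C4, the bond between the two cis carbinol carbons of the cyclohexane that lie anti to the C5 oxygen. A samarium diiodide pinacol coupling of a 1,6-dialdehyde forms this bond, closes the six-membered ring and sets C3 and C4 in one operation, steered by the C5 benzyloxy group and the axial C1 methoxymethoxy group. The precursor holds C1 (from L-malic acid by self-regenerating allylation) as MOM ether and tert-butyl ester, and C5, set by a reagent-controlled ketone reduction, as benzyl ether; both aldehydes arise by ozonolysis. Tin-directed malonylation of the equatorial O4, caffeoylation of O5 and one acid step finish the target.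

Key step: step 11

Remark: quinic acid locants (C1 = carbinol carbon bearing the carboxyl group; O3, O4, O5 = the secondary oxygens) are used for all compounds, open-chain ones included.

Step 1
Reactants: 1 L-malic acid; 2 pivalaldehyde
Product: 3 2-[(2S,4S)-2-tert-butyl-5-oxo-1,3-dioxolan-4-yl]acetic acid
Conditions: TsOH·H2O (cat.), H2SO4 (cat.), pentane, reflux, Dean–Stark; recrystallisation
Reagents that add atoms: none
Why: Acid-catalysed acetalisation of the α-hydroxy acid unit under water removal gives the dioxolanone, and the new acetal centre is set by the malic acid centre because the cis isomer (tert-butyl and carboxymethyl on one face) is thermodynamically favoured and crystallises.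

Step 2
Reactants: 3 2-[(2S,4S)-2-tert-butyl-5-oxo-1,3-dioxolan-4-yl]acetic acid; 4 allyl bromide
Product: 5 2-[(2S,4S)-2-tert-butyl-5-oxo-4-(prop-2-en-1-yl)-1,3-dioxolan-4-yl]acetic acid
Conditions: LiN(SiMe3)2 (2.2 equiv), THF, −78 °C; then 4, −78 → −20 °C; 1 M HCl work-up
Reagents that add atoms: none
Why: Seebach alkylation with self-regeneration of the stereocentre, in which the carboxylate–enolate dianion is allylated on the face anti to the tert-butyl group, so that allyl takes the place of the former hydrogen with overall retention and fixes the quaternary C1.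

Step 3
Reactants: 5 2-[(2S,4S)-2-tert-butyl-5-oxo-4-(prop-2-en-1-yl)-1,3-dioxolan-4-yl]acetic acid
Product: 6 2-[(2S,4S)-2-tert-butyl-5-oxo-4-(prop-2-en-1-yl)-1,3-dioxolan-4-yl]-N-methoxy-N-methylacetamide
Conditions: MeNH(OMe)·HCl, EDC·HCl, N-methylmorpholine, CH2Cl2, 0 °C → rt
Reagents that add atoms: N,O-dimethylhydroxylamine hydrochloride, CNOC.Cl
Why: Carbodiimide amide coupling converts only the free carboxyl group into the Weinreb amide, since the weakly nucleophilic hydroxylamine should not open the hindered dioxolanone.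

Step 4
Reactants: 6 2-[(2S,4S)-2-tert-butyl-5-oxo-4-(prop-2-en-1-yl)-1,3-dioxolan-4-yl]-N-methoxy-N-methylacetamide
Product: 7 (2S)-2-hydroxy-2-{2-[methoxy(methyl)amino]-2-oxoethyl}pent-4-enoic acid
Conditions: LiOH, THF/H2O, 0 °C → rt; then 1 M HCl to pH 3
Reagents that add atoms: lithium hydroxide, [Li+].[OH-]
Why: Saponification of the activated acylal lactone releases pivalaldehyde and the α-hydroxy acid under conditions that leave the Weinreb amide intact and cannot epimerise the quaternary centre.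

Step 5
Reactants: 7 (2S)-2-hydroxy-2-{2-[methoxy(methyl)amino]-2-oxoethyl}pent-4-enoic acid
Product: 8 tert-butyl (2S)-2-hydroxy-2-{2-[methoxy(methyl)amino]-2-oxoethyl}pent-4-enoate
Conditions: tert-butyl 2,2,2-trichloroacetimidate, cyclohexane/CH2Cl2, rt
Reagents that add atoms: tert-butyl 2,2,2-trichloroacetimidate, CC(C)(C)OC(=N)C(Cl)(Cl)Cl
Why: Imidate tert-butylation, in which the carboxylic acid protonates the imidate and captures the tert-butyl cation, esterifies the hindered acid without touching the tertiary alcohol or the amide.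

Step 6
Reactants: 8 tert-butyl (2S)-2-hydroxy-2-{2-[methoxy(methyl)amino]-2-oxoethyl}pent-4-enoate
Product: 9 tert-butyl (2S)-2-{2-[methoxy(methyl)amino]-2-oxoethyl}-2-(methoxymethoxy)pent-4-enoate
Conditions: MOMCl, i-Pr2NEt, Bu4NI (cat.), 1,2-dichloroethane, 50 °C
Reagents that add atoms: chloromethyl methyl ether, COCCl
Why: MOM protection by alkylation of the tertiary alcohol with the iodide formed in situ masks O1, which prevents lactol formation with the later C4 aldehyde and supplies a donor oxygen for samarium in the key step.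

Step 7
Reactants: 9 tert-butyl (2S)-2-{2-[methoxy(methyl)amino]-2-oxoethyl}-2-(methoxymethoxy)pent-4-enoate; 10 (2-methylprop-1-en-1-yl)magnesium bromide
Product: 11 tert-butyl (2S)-2-(methoxymethoxy)-2-(4-methyl-2-oxopent-3-en-1-yl)pent-4-enoate
Conditions: THF, −20 → 0 °C; cold aq. NH4Cl
Reagents that add atoms: none
Why: Weinreb ketone synthesis, in which the Grignard reagent adds once through a stable magnesium chelate that collapses only on work-up, while the tert-butyl ester on the quaternary carbon is too hindered to compete and the β,β-disubstituted enone resists conjugate addition.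

Step 8
Reactants: 11 tert-butyl (2S)-2-(methoxymethoxy)-2-(4-methyl-2-oxopent-3-en-1-yl)pent-4-enoate
Product: 12 tert-butyl (2S)-2-[(2R)-2-hydroxy-4-methylpent-3-en-1-yl]-2-(methoxymethoxy)pent-4-enoate
Conditions: (S)-2-methyl-CBS-oxazaborolidine (0.3 equiv), catecholborane, toluene, −78 °C
Reagents that add atoms: none
Why: Corey–Bakshi–Shibata reduction, in which the (S)-oxazaborolidine binds the enone with the alkenyl group as the larger substituent and delivers hydride to the face that gives the (R)-carbinol at C5 under reagent control, catecholborane leaving both alkenes untouched.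

Step 9
Reactants: 12 tert-butyl (2S)-2-[(2R)-2-hydroxy-4-methylpent-3-en-1-yl]-2-(methoxymethoxy)pent-4-enoate
Product: 13 tert-butyl (2S)-2-[(2R)-2-(benzyloxy)-4-methylpent-3-en-1-yl]-2-(methoxymethoxy)pent-4-enoate
Conditions: 2-benzyloxy-1-methylpyridinium triflate, MgO, PhCF3, 83 °C
Reagents that add atoms: 2-benzyloxy-1-methylpyridinium trifluoromethanesulfonate, C[n+]1ccccc1OCc1ccccc1.[O-]S(=O)(=O)C(F)(F)F
Why: Dudley benzylation transfers benzyl from the pyridinium salt under neutral conditions, so the allylic carbinol is neither ionised nor lactonised onto the tert-butyl ester and C5 keeps its configuration.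

Step 10
Reactants: 13 tert-butyl (2S)-2-[(2R)-2-(benzyloxy)-4-methylpent-3-en-1-yl]-2-(methoxymethoxy)pent-4-enoate
Product: 14 tert-butyl (2R,4R)-4-(benzyloxy)-2-(methoxymethoxy)-5-oxo-2-(2-oxoethyl)pentanoate
Conditions: O3, CH2Cl2, −78 °C; then PPh3, −78 °C → rt; used crude at once
Reagents that add atoms: ozone, [O-][O+]=O
Why: Ozonolysis with reductive work-up cleaves the terminal and the trisubstituted alkene to the C3 and C4 aldehydes, and the neutral work-up avoids β-elimination of the C1 ether and epimerisation at C5.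

Step 11
Reactants: 14 tert-butyl (2R,4R)-4-(benzyloxy)-2-(methoxymethoxy)-5-oxo-2-(2-oxoethyl)pentanoate
Product: 15 tert-butyl (1S,3R,4R,5R)-5-(benzyloxy)-3,4-dihydroxy-1-(methoxymethoxy)cyclohexane-1-carboxylate
Conditions: SmI2 (3 equiv, 0.1 M in THF), t-BuOH (3 equiv), THF, −78 → −20 °C; aq. NaHCO3
Reagents that add atoms: none
Why: SmI2 transfers one electron to each aldehyde (or to one, the ketyl then adding to the second samarium-bound carbonyl), the carbon radicals couple to form C3–C4, and the trivalent samarium diolate is protonated on work-up. The closest known reaction type is the samarium diiodide pinacol cyclisation of α-alkoxy 1,6-dialdehydes to cis-cyclohexane-1,2-diols used for cyclitols. The six-membered carbocycle closes by intramolecular ketyl–carbonyl coupling (6-exo-trig in the stepwise picture) through a chair-like array with the C1 tert-butyl ester and the C5 benzyloxy group equatorial and the C1 methoxymethoxy group axial. At C4 the controlling element is the C5 stereocentre, since steric and dipole repulsion between the samarium-bound oxygen and the adjacent benzyloxy group puts O4 trans to O5. At C3 the controlling element is the samarium bridge between the two oxygens, which holds O3 cis to O4 and hence axial, on the face of the axial C1 methoxymethoxy group that can act as a further ligand. The step needs the 3,4-cis/4,5-trans diastereomer out of four and coupling faster than simple reduction or β-elimination, which the preset C1 and C5 centres, the 1,6-spacing of the aldehydes and the low temperature without HMPA should secure.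

Step 12
Reactants: 15 tert-butyl (1S,3R,4R,5R)-5-(benzyloxy)-3,4-dihydroxy-1-(methoxymethoxy)cyclohexane-1-carboxylate; 16 mono-tert-butyl malonate
Product: 18 tert-butyl (1S,3R,4R,5R)-5-(benzyloxy)-4-[(3-tert-butoxy-3-oxopropanoyl)oxy]-3-hydroxy-1-(methoxymethoxy)cyclohexane-1-carboxylate, via stannylene acetal 17 (not isolated)
Conditions: Bu2SnO, toluene, reflux, Dean–Stark; then at 0 °C a solution of t-BuO2CCH2COCl (made from 16 and 1-chloro-N,N,2-trimethylprop-1-en-1-amine, CH2Cl2, 0 °C)
Reagents that add atoms: none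
Why: Tin-mediated regioselective acylation, in which the dibutylstannylene acetal of the cis-3,4-diol raises the nucleophilicity of the equatorial oxygen, so the acid chloride acylates O4 and leaves the axial O3 free, as with cis-diols of pyranosides.

Step 13
Reactants: 18 tert-butyl (1S,3R,4R,5R)-5-(benzyloxy)-4-[(3-tert-butoxy-3-oxopropanoyl)oxy]-3-hydroxy-1-(methoxymethoxy)cyclohexane-1-carboxylate
Product: 19 tert-butyl (1R,3R,4S,5R)-5-(benzyloxy)-4-[(3-tert-butoxy-3-oxopropanoyl)oxy]-1-(methoxymethoxy)-3-[(triethylsilyl)oxy]cyclohexane-1-carboxylate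
Conditions: TESOTf, 2,6-lutidine, CH2Cl2, −78 °C
Reagents that add atoms: triethylsilyl trifluoromethanesulfonate, CC[Si](CC)(CC)OS(=O)(=O)C(F)(F)F
Why: Silylation with a silyl triflate and a hindered non-nucleophilic base caps the axial O3 at low temperature, which blocks malonyl migration to O3 and later acylation there.

Step 14
Reactants: 19 tert-butyl (1R,3R,4S,5R)-5-(benzyloxy)-4-[(3-tert-butoxy-3-oxopropanoyl)oxy]-1-(methoxymethoxy)-3-[(triethylsilyl)oxy]cyclohexane-1-carboxylate
Product: 20 tert-butyl (1R,3R,4S,5R)-4-[(3-tert-butoxy-3-oxopropanoyl)oxy]-5-hydroxy-1-(methoxymethoxy)-3-[(triethylsilyl)oxy]cyclohexane-1-carboxylate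
Conditions: H2 (1 atm), Pd(OH)2/C, EtOAc, rt
Reagents that add atoms: none
Why: Catalytic hydrogenolysis cleaves the benzyl ether at O5 under neutral conditions that spare silyl ether, acetal and esters and offer no base to promote acyl migration.

Step 15
Reactants: 21 caffeic acid
Product: 23 (E)-3-[3,4-bis(methoxymethoxy)phenyl]prop-2-enoic acid, via methoxymethyl ester 22 (not isolated)
Conditions: MOMCl, i-Pr2NEt, CH2Cl2, 0 °C → rt; then LiOH, THF/MeOH/H2O, rt; dilute HCl to pH 4 at 0 °C
Reagents that add atoms: chloromethyl methyl ether, COCCl; lithium hydroxide, [Li+].[OH-]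
Why: Exhaustive MOM alkylation protects both phenols and the acid, and mild saponification of the labile methoxymethyl ester then returns the free acid with the (E)-alkene unchanged.

Step 16
Reactants: 20 tert-butyl (1R,3R,4S,5R)-4-[(3-tert-butoxy-3-oxopropanoyl)oxy]-5-hydroxy-1-(methoxymethoxy)-3-[(triethylsilyl)oxy]cyclohexane-1-carboxylate; 23 (E)-3-[3,4-bis(methoxymethoxy)phenyl]prop-2-enoic acid
Product: 24 tert-butyl (1R,3R,4S,5R)-5-{[(2E)-3-[3,4-bis(methoxymethoxy)phenyl]prop-2-enoyl]oxy}-4-[(3-tert-butoxy-3-oxopropanoyl)oxy]-1-(methoxymethoxy)-3-[(triethylsilyl)oxy]cyclohexane-1-carboxylate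
Conditions: EDC·HCl, DMAP, CH2Cl2, 0 °C → rt
Reagents that add atoms: none
Why: Steglich esterification, in which DMAP transfers the carbodiimide-activated cinnamoyl group to the only free hydroxyl, the equatorial O5.

Step 17
Reactants: 24 tert-butyl (1R,3R,4S,5R)-5-{[(2E)-3-[3,4-bis(methoxymethoxy)phenyl]prop-2-enoyl]oxy}-4-[(3-tert-butoxy-3-oxopropanoyl)oxy]-1-(methoxymethoxy)-3-[(triethylsilyl)oxy]cyclohexane-1-carboxylate
Product: 25 (1S,3R,4R,5R)-4-[(carboxyacetyl)oxy]-5-{[(2E)-3-(3,4-dihydroxyphenyl)prop-2-enoyl]oxy}-1,3-dihydroxycyclohexane-1-carboxylic acid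
Conditions: TFA/CH2Cl2/H2O (10:10:1), 1,3-dimethoxybenzene, 0 °C → rt; cold evaporation, C18 chromatography
Reagents that add atoms: none
Why: Global acidolysis removes the two tert-butyl esters, the three methoxymethyl acetals and the triethylsilyl ether in one operation, under which carboxylic esters and the (E)-alkene persist and acyl migration is slow, the dimethoxybenzene trapping the cations released.

Compound list
1 | L-malic acid | O[C@@H](CC(O)=O)C(O)=O | starting material
2 | pivalaldehyde | CC(C)(C)C=O | starting material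
3 | 2-[(2S,4S)-2-tert-butyl-5-oxo-1,3-dioxolan-4-yl]acetic acid | CC(C)(C)[C@H]1O[C@@H](CC(=O)O)C(=O)O1 | intermediate
4 | allyl bromide | C=CCBr | starting material
5 | 2-[(2S,4S)-2-tert-butyl-5-oxo-4-(prop-2-en-1-yl)-1,3-dioxolan-4-yl]acetic acid | CC(C)(C)[C@H]1O[C@@](CC=C)(CC(=O)O)C(=O)O1 | intermediate
6 | 2-[(2S,4S)-2-tert-butyl-5-oxo-4-(prop-2-en-1-yl)-1,3-dioxolan-4-yl]-N-methoxy-N-methylacetamide | CC(C)(C)[C@H]1O[C@@](CC=C)(CC(=O)N(C)OC)C(=O)O1 | intermediate
7 | (2S)-2-hydroxy-2-{2-[methoxy(methyl)amino]-2-oxoethyl}pent-4-enoic acid | C=CC[C@](O)(CC(=O)N(C)OC)C(=O)O | intermediate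
8 | tert-butyl (2S)-2-hydroxy-2-{2-[methoxy(methyl)amino]-2-oxoethyl}pent-4-enoate | C=CC[C@](O)(CC(=O)N(C)OC)C(=O)OC(C)(C)C | intermediate
9 | tert-butyl (2S)-2-{2-[methoxy(methyl)amino]-2-oxoethyl}-2-(methoxymethoxy)pent-4-enoate | C=CC[C@](OCOC)(CC(=O)N(C)OC)C(=O)OC(C)(C)C | intermediate
10 | (2-methylprop-1-en-1-yl)magnesium bromide | CC(C)=C[Mg]Br | starting material
11 | tert-butyl (2S)-2-(methoxymethoxy)-2-(4-methyl-2-oxopent-3-en-1-yl)pent-4-enoate | C=CC[C@](OCOC)(CC(=O)C=C(C)C)C(=O)OC(C)(C)C | intermediate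
12 | tert-butyl (2S)-2-[(2R)-2-hydroxy-4-methylpent-3-en-1-yl]-2-(methoxymethoxy)pent-4-enoate | C=CC[C@](OCOC)(C[C@@H](O)C=C(C)C)C(=O)OC(C)(C)C | intermediate
13 | tert-butyl (2S)-2-[(2R)-2-(benzyloxy)-4-methylpent-3-en-1-yl]-2-(methoxymethoxy)pent-4-enoate | C=CC[C@](OCOC)(C[C@@H](OCc1ccccc1)C=C(C)C)C(=O)OC(C)(C)C | intermediate
14 | tert-butyl (2R,4R)-4-(benzyloxy)-2-(methoxymethoxy)-5-oxo-2-(2-oxoethyl)pentanoate (pinacol precursor) | O=CC[C@@](OCOC)(C(=O)OC(C)(C)C)C[C@@H](OCc1ccccc1)C=O | intermediate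
15 | tert-butyl (1S,3R,4R,5R)-5-(benzyloxy)-3,4-dihydroxy-1-(methoxymethoxy)cyclohexane-1-carboxylate (tert-butyl 5-O-benzyl-1-O-(methoxymethyl)quinate) | O[C@@H]1[C@H](O)C[C@@](OCOC)(C(=O)OC(C)(C)C)C[C@H]1OCc1ccccc1 | intermediate
16 | mono-tert-butyl malonate (3-tert-butoxy-3-oxopropanoic acid) | CC(C)(C)OC(=O)CC(=O)O | starting material
17 | 3,4-O-dibutylstannylene acetal of 15 | CCCC[Sn]2(CCCC)O[C@@H]1[C@H](O2)C[C@@](OCOC)(C(=O)OC(C)(C)C)C[C@H]1OCc1ccccc1 | intermediate
18 | tert-butyl (1S,3R,4R,5R)-5-(benzyloxy)-4-[(3-tert-butoxy-3-oxopropanoyl)oxy]-3-hydroxy-1-(methoxymethoxy)cyclohexane-1-carboxylate | CC(C)(C)OC(=O)CC(=O)O[C@@H]1[C@H](O)C[C@@](OCOC)(C(=O)OC(C)(C)C)C[C@H]1OCc1ccccc1 | intermediate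
19 | tert-butyl (1R,3R,4S,5R)-5-(benzyloxy)-4-[(3-tert-butoxy-3-oxopropanoyl)oxy]-1-(methoxymethoxy)-3-[(triethylsilyl)oxy]cyclohexane-1-carboxylate | CC(C)(C)OC(=O)CC(=O)O[C@@H]1[C@H](O[Si](CC)(CC)CC)C[C@@](OCOC)(C(=O)OC(C)(C)C)C[C@H]1OCc1ccccc1 | intermediate
20 | tert-butyl (1R,3R,4S,5R)-4-[(3-tert-butoxy-3-oxopropanoyl)oxy]-5-hydroxy-1-(methoxymethoxy)-3-[(triethylsilyl)oxy]cyclohexane-1-carboxylate | CC(C)(C)OC(=O)CC(=O)O[C@@H]1[C@H](O[Si](CC)(CC)CC)C[C@@](OCOC)(C(=O)OC(C)(C)C)C[C@H]1O | intermediate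
21 | caffeic acid | O=C(O)/C=C/c1ccc(O)c(O)c1 | starting material
22 | methoxymethyl (E)-3-[3,4-bis(methoxymethoxy)phenyl]prop-2-enoate | COCOC(=O)/C=C/c1ccc(OCOC)c(OCOC)c1 | intermediate
23 | (E)-3-[3,4-bis(methoxymethoxy)phenyl]prop-2-enoic acid | O=C(O)/C=C/c1ccc(OCOC)c(OCOC)c1 | intermediate
24 | tert-butyl (1R,3R,4S,5R)-5-{[(2E)-3-[3,4-bis(methoxymethoxy)phenyl]prop-2-enoyl]oxy}-4-[(3-tert-butoxy-3-oxopropanoyl)oxy]-1-(methoxymethoxy)-3-[(triethylsilyl)oxy]cyclohexane-1-carboxylate | CC(C)(C)OC(=O)CC(=O)O[C@@H]1[C@H](O[Si](CC)(CC)CC)C[C@@](OCOC)(C(=O)OC(C)(C)C)C[C@H]1OC(=O)/C=C/c1ccc(OCOC)c(OCOC)c1 | intermediate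
25 | (1S,3R,4R,5R)-4-[(carboxyacetyl)oxy]-5-{[(2E)-3-(3,4-dihydroxyphenyl)prop-2-enoyl]oxy}-1,3-dihydroxycyclohexane-1-carboxylic acid (4-O-malonyl-5-O-caffeoylquinic acid) | O=C(O)CC(=O)O[C@@H]1[C@H](O)C[C@@](O)(C(=O)O)C[C@H]1OC(=O)/C=C/c1ccc(O)c(O)c1 | target

Total step count: 17. Longest linear sequence: 16 steps (steps 1–14, 16 and 17); step 15 is a one-step side branch.

Steps most likely to fail

Step 11 (key step). The ketyl coupling may show poor diastereoselectivity (trans-diol, or the diol cis to O5), or the C3 aldehyde arm may lose its β-alkoxy group before coupling. The fallback closes the same C3–C4 bond by olefin metathesis and sets out from diene 13. Ring-closing metathesis with the second-generation Grubbs catalyst (CH2Cl2, 40 °C) should give tert-butyl (1S,5R)-5-(benzyloxy)-1-(methoxymethoxy)cyclohex-3-ene-1-carboxylate F1. Dihydroxylation with OsO4 (cat.) and N-methylmorpholine N-oxide, expected on the face anti to the allylic benzyloxy group, then comes back to the route at diol 15.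

Step 8. The oxazaborolidine may discriminate the two ketone faces insufficiently, because the alkyl side of the enone is branched. The fallback uses an ynone and a ruthenium transfer hydrogenation and sets out from Weinreb amide 9.
- 1-Propynylmagnesium bromide should give tert-butyl (2S)-2-(methoxymethoxy)-2-(2-oxopent-3-yn-1-yl)pent-4-enoate F2.
- Noyori transfer hydrogenation with RuCl[(R,R)-TsDPEN](p-cymene) in 2-propanol, where the alkynyl group takes the role of the aryl group, should give tert-butyl (2S)-2-[(2R)-2-hydroxypent-3-yn-1-yl]-2-(methoxymethoxy)pent-4-enoate F3.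
- Benzylation as in step 9 should give tert-butyl (2S)-2-[(2R)-2-(benzyloxy)pent-3-yn-1-yl]-2-(methoxymethoxy)pent-4-enoate F4.
- Semihydrogenation over Pd/CaCO3 poisoned with Pb(OAc)2 and quinoline should give tert-butyl (2S)-2-[(2R,3Z)-2-(benzyloxy)pent-3-en-1-yl]-2-(methoxymethoxy)pent-4-enoate F5.
- Ozonolysis as in step 10 comes back to the route at dialdehyde 14.

Step 12. Acylation may occur at the axial O3, or the malonyl group may migrate from O4 to O3. The fallback blocks the axial oxygen first by the stereoelectronic rule of orthoester opening and sets out from diol 15.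
- 2-Chloro-1,1,1-trimethoxyethane with catalytic camphorsulfonic acid should give tert-butyl 5-O-benzyl-3,4-O-(2-chloro-1-methoxyethylidene)-1-O-(methoxymethyl)quinate F6.
- Mild hydrolysis in aqueous acetic acid should open it to the axial ester, tert-butyl 5-O-benzyl-3-O-(chloroacetyl)-1-O-(methoxymethyl)quinate F7.
- Steglich esterification of the free equatorial O4 with 16 (EDC·HCl, DMAP) should give tert-butyl 5-O-benzyl-4-O-(3-tert-butoxy-3-oxopropanoyl)-3-O-(chloroacetyl)-1-O-(methoxymethyl)quinate F8.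
- Thiourea with NaHCO3 in ethanol removes the chloroacetyl group and comes back to the route at 18.

Further compounds
F1 | step 11 | tert-butyl (1S,5R)-5-(benzyloxy)-1-(methoxymethoxy)cyclohex-3-ene-1-carboxylate | C1=CC[C@@](OCOC)(C(=O)OC(C)(C)C)C[C@H]1OCc1ccccc1
F2 | step 8 | tert-butyl (2S)-2-(methoxymethoxy)-2-(2-oxopent-3-yn-1-yl)pent-4-enoate | C=CC[C@](OCOC)(CC(=O)C#CC)C(=O)OC(C)(C)C
F3 | step 8 | tert-butyl (2S)-2-[(2R)-2-hydroxypent-3-yn-1-yl]-2-(methoxymethoxy)pent-4-enoate | C=CC[C@](OCOC)(C[C@@H](O)C#CC)C(=O)OC(C)(C)C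
F4 | step 8 | tert-butyl (2S)-2-[(2R)-2-(benzyloxy)pent-3-yn-1-yl]-2-(methoxymethoxy)pent-4-enoate | C=CC[C@](OCOC)(C[C@@H](OCc1ccccc1)C#CC)C(=O)OC(C)(C)C
F5 | step 8 | tert-butyl (2S)-2-[(2R,3Z)-2-(benzyloxy)pent-3-en-1-yl]-2-(methoxymethoxy)pent-4-enoate | C=CC[C@](OCOC)(C[C@@H](OCc1ccccc1)/C=C\C)C(=O)OC(C)(C)C
F6 | step 12 | tert-butyl 5-O-benzyl-3,4-O-(2-chloro-1-methoxyethylidene)-1-O-(methoxymethyl)quinate | COC3(CCl)O[C@@H]1[C@H](O3)C[C@@](OCOC)(C(=O)OC(C)(C)C)C[C@H]1OCc1ccccc1
F7 | step 12 | tert-butyl 5-O-benzyl-3-O-(chloroacetyl)-1-O-(methoxymethyl)quinate | O[C@@H]1[C@H](OC(=O)CCl)C[C@@](OCOC)(C(=O)OC(C)(C)C)C[C@H]1OCc1ccccc1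
F8 | step 12 | tert-butyl 5-O-benzyl-4-O-(3-tert-butoxy-3-oxopropanoyl)-3-O-(chloroacetyl)-1-O-(methoxymethyl)quinate | CC(C)(C)OC(=O)CC(=O)O[C@@H]1[C@H](OC(=O)CCl)C[C@@](OCOC)(C(=O)OC(C)(C)C)C[C@H]1OCc1ccccc1
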